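The runs stem from a simulated flask for substances that don't exist; noise was put on by code.

Single product leaves by two doors, and both rates carry the same factor c(single product). Doubling runs at k(double)·c(reagent)·c(single product), trapping at k(trap)·c(capture agent)·c(single product). Dividing one rate by the other removes c(single product) and time, so the flask's course rests on the ratio s·c(reagent)/c(capture agent), where s = k(double)/k(trap) is the selectivity factor. The first step, substrate with reagent, drops out of this ratio.

| flask | substrate | reagent | capture agent | remark | time |
|---|---|---|---|---|---|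
| south | 0.050 M | 0.013 M | 0.015 M | run made earlier |  |
| south-east | 0.050 M | 0.10 M | 0.015 M | run made earlier |  |
| Tuesday's | 0.050 M | 0.0250 M | 0.0150 M |  | 15 h |
| Monday's | 0.050 M | 0.0600 M | 0.0150 M |  | 15 h |
| Thursday's | 0.050 M | 0.125 M | 0.0150 M |  | 15 h |

| run | time / h | single product / % | double product / % | substrate / % |
|---|---|---|---|---|
| south | 1.50 | 4.4 | 1.6 | 77.2 |
| south | 3.00 | 0.7 | 2.4 | 76.6 |
| south | 5.00 | 0.6 | 1.4 | 76.6 |
| south | 6.00 | 0 | 2.6 | 76.7 |
| south | 8.00 | 0.9 | 3.1 | 76.5 |
| south | 10.0 | 0 | 2.8 | 76.7 |
| south-east | 0.833 | 9.3 | 59.9 | 12.3 |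
| south-east | 1.33 | 5.4 | 66.0 | 6.6 |
| south-east | 2.00 | 1.7 | 70.1 | 3.3 |
| south-east | 3.00 | 0.5 | 70.9 | 1.8 |
| south-east | 5.00 | 0.7 | 72.3 | 0.8 |
| south-east | 6.00 | 0.8 | 72.4 | 0 |
| south-east | 10.0 | 0.3 | 70.9 | 0 |

(each reading ± 0.5 percentage points)

* single product at the end, in percent of the substrate charged, for each flask in turn (Tuesday's, Monday's, Thursday's)

- the numbers in the tables scatter by 0.5 percentage points (one standard deviation)
- candidate steps: substrate + reagent -> single product + by-product; reagent + single product -> double product + by-product; single product + capture agent -> trapped intermediate; double product -> over-reaction product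

Written per logarithm of capture agent, the ratio integrates to: double product formed = s × mean c(reagent) × ln(c(capture agent) at start / c(capture agent) now). The south-east run serves at 0.833 h. The balances give c(reagent) falling from 0.10 M to 0.0262 M and c(capture agent) from 0.015 M to 0.00575 M. With the logarithmic mean 0.0551 M and 59.9 % double product, the reading is s = 0.567.

At charge the ratio is 0.945 on Tuesday's, 2.27 on Monday's and 4.72 on Thursday's. Thursday's reagent exceeds the 100 mM that full doubling takes, so my reckoning puts its single product at zero. Monday's charge falls below that amount, as does Tuesday's, and for these two flasks I commit to no figure. The forecast gives 5 %, 16 % and 0 %, the last because “reagent stays in excess”.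

The flasks give 2.04 %, 8.63 % and <0.001 %. Monday's flask ends with 0 % of its reagent and 20.7 % of its substrate.

    substrate + reagent → single product + by-product (k = 0.0150 M⁻¹ s⁻¹)
    reagent + single product → double product + by-product (k = 0.0250 M⁻¹ s⁻¹)
    single product + capture agent → trapped intermediate (k = 0.0460 M⁻¹ s⁻¹)
    double product → over-reaction product (k = 1.70 × 10⁻⁶ s⁻¹)

Thursday's flask tests s: its reagent falls to 28 % of charge and its capture agent to 32 %. The logarithmic mean is 0.0709 M, so s predicts 91.3 % doubled substrate, against 79.6 % stored as double and over-reaction product together.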